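**Assumptions:** 4,6-Dimethoxy-2-pyrone is purchasable. The (2S)- and (2R)-C2 diastereomers of the pentakis-MOM flavanone are separable by preparative HPLC.

## Retrosynthetic overview
1. Norkurarinol (1) comes from global MOM removal of the pentakis-MOM flavanone (17). That flavanone comes from oxa-Michael closure of the MOM-protected 2'-hydroxychalcone (2). The chalcone comes from Claisen–Schmidt condensation of acetophenone (3) with 2,4-bis(MOM-oxy)benzaldehyde (4).
2. The A ring of 3 is built by an inverse-demand [4+2] cycloaddition/retro-[4+2] loss of CO2 between 3-acetyl-4,6-dimethoxy-2-pyrone (5) and siloxyalkyne (6). The alkyne carbons become C8 (which carries the lavandulyl CH2) and C8a (the O1 carbon).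
3. Siloxyalkyne 6 comes from Kowalski homologation of ester 7, which comes from (R)-limonene 1,2-oxide (8). The limonene C4 centre becomes C2'' (R) and is never touched. In the homologation the CH2Br2 carbon becomes the alkyne carbon C8, and the former ester/aldehyde carbon becomes the O-bearing alkyne carbon C8a.
4. Ring order: A ring (cycloaddition), then C ring (oxa-Michael, with C2 epimers separated), then global MOM removal.

## Route

**Step 1**
Reactants: 8, (R)-(+)-limonene 1,2-oxide (cis/trans mixture)
Product: 9, (3R)-6-oxo-3-(prop-1-en-2-yl)heptanal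
Conditions: H5IO6, THF/H2O, 0 °C → rt
Reagents that add atoms: water, O
Why: Periodic acid opens the epoxide to the diol in situ and cleaves it (Malaprade cleavage), leaving the isopropenyl group and the C4 stereocentre untouched. The epoxide centres are destroyed, so the cis/trans ratio is irrelevant and no new stereocentre forms.

**Step 2**
Reactants: 9
Product: 10, (3R)-6-oxo-3-(prop-1-en-2-yl)heptanoic acid
Conditions: NaClO2, NaH2PO4, 2-methyl-2-butene, t-BuOH/H2O, rt
Reagents that add atoms: sodium chlorite, [Na+].[O-]Cl=O (adds O)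
Why: Pinnick oxidation is selective for the aldehyde. The methyl ketone survives, and the alkene scavenger protects the isopropenyl group. The stereocentre is β to the carbonyl and cannot epimerise.

**Step 3**
Reactants: 10
Product: 11, (3R)-6-hydroxy-6-methyl-3-(prop-1-en-2-yl)heptanoic acid
Conditions: MeMgBr (3 equiv), THF, −78 → 0 °C; aq. NH4Cl
Reagents that add atoms: methylmagnesium bromide, C[Mg]Br (adds CH3)
Why: The first equivalent forms the inert carboxylate, so the later equivalents add only to the methyl ketone (Grignard addition). The new carbinol carbon carries two identical methyls, so it is not a stereocentre.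

**Step 4**
Reactants: 11
Product: 12, methyl (3R)-6-hydroxy-6-methyl-3-(prop-1-en-2-yl)heptanoate
Conditions: TMSCHN2, MeOH/PhMe, 0 °C → rt
Reagents that add atoms: trimethylsilyldiazomethane, C[Si](C)(C)C=[N+]=[N-] (adds CH3)
Why: Diazoalkane O-methylation of the acid is mild and leaves the hindered tertiary alcohol and the alkene alone.

**Step 5**
Reactants: 12
Product: 7, methyl (3R)-6-(methoxymethoxy)-6-methyl-3-(prop-1-en-2-yl)heptanoate
Conditions: MOMCl, i-Pr2NEt, TBAI (cat.), CH2Cl2, 40 °C
Reagents that add atoms: chloromethyl methyl ether, COCCl (adds CH3OCH2)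
Why: MOM acetal formation masks the tertiary OH so it survives the organolithiums of the next step and the thiolate later. It is removed together with the other MOM groups at the end.

**Step 6**
Reactants: 7
Product: 6, {[(4R)-7-(methoxymethoxy)-7-methyl-4-(prop-1-en-2-yl)oct-1-yn-1-yl]oxy}tri(propan-2-yl)silane
Conditions: (i) CH2Br2, LiTMP, THF, −78 °C; (ii) n-BuLi (3 equiv), −78 °C; (iii) TIPSCl, −78 °C → rt
Reagents that add atoms: dibromomethane, BrCBr (adds C); triisopropylsilyl chloride, CC(C)[Si](Cl)(C(C)C)C(C)C (adds Si(iPr)3)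
Why: Kowalski ester homologation goes through the dibromomethyl ketone. Lithium–halogen exchange and 1,2-shift of the alkyl group onto the carbenoid carbon give a lithium ynolate, which is O-silylated to the siloxyalkyne. The CH2Br2 carbon ends up bearing the CH2R group (future C8), and the former ester carbon bears the oxygen (future C8a). The stereocentre is remote and is not epimerised.

**Step 7**
Reactants: 13, 4,6-dimethoxy-2H-pyran-2-one
Product: 5, 3-acetyl-4,6-dimethoxy-2H-pyran-2-one
Conditions: Ac2O, BF3·OEt2, CH2Cl2, 0 °C → rt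
Reagents that add atoms: acetic anhydride, CC(=O)OC(C)=O (adds COCH3)
Why: Electrophilic C-acylation (Friedel–Crafts type) occurs at C3, the nucleophilic carbon of the vinylogous carbonate flanked by the lactone carbonyl and the 4-OMe. Any C5 isomer is removed by chromatography. The acetyl group makes the pyrone an electron-poor diene and becomes the aryl ketone (C4) of the flavanone.

**Step 8**
Reactants: 5 + 6
Product: 14, 1-{2-(triisopropylsilyloxy)-4,6-dimethoxy-3-[(2R)-5-(methoxymethoxy)-5-methyl-2-(prop-1-en-2-yl)hexyl]phenyl}ethan-1-one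
Conditions: toluene, BHT, 130 °C, sealed tube
Reagents that add atoms: none (CO2 is lost)
Why: Diels–Alder cycloaddition followed by retro-Diels–Alder loss of CO2 gives the arene directly. The nucleophilic β-carbon of the siloxyalkyne bonds to pyrone C6, and the O-bearing carbon bonds to C3. This places the CH2R group at C8 between two oxygenated carbons and the acetyl at C4a. The C2'' stereocentre is remote and unaffected.

**Step 9**
Reactants: 14
Product: 15, 1-{2,4,6-trihydroxy-3-[(2R)-5-(methoxymethoxy)-5-methyl-2-(prop-1-en-2-yl)hexyl]phenyl}ethan-1-one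
Conditions: NaSEt (8 equiv), DMF, 140 °C; aq. NH4Cl
Reagents that add atoms: none
Why: Thiolate cleaves aryl methyl ethers by SN2 at the methyl carbon and also removes the aryl TIPS ether by attack at silicon. The tertiary MOM ether and the alkene survive, whereas a Lewis-acid demethylation would destroy them.

**Step 10**
Reactants: 15
Product: 3, 1-{2-hydroxy-4,6-bis(methoxymethoxy)-3-[(2R)-5-(methoxymethoxy)-5-methyl-2-(prop-1-en-2-yl)hexyl]phenyl}ethan-1-one
Conditions: MOMCl (2.2 equiv), i-Pr2NEt, CH2Cl2, 0 °C
Reagents that add atoms: chloromethyl methyl ether, COCCl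
Why: The 4'-OH is the most acidic and is not chelated, so it reacts first, followed by the less hindered 6'-OH. The 2'-OH is flanked by the lavandulyl group and chelated to the ketone, so it stays free. This ensures ring closure later at the O next to C8.

**Step 11**
Reactants: 16, 2,4-dihydroxybenzaldehyde
Product: 4, 2,4-bis(methoxymethoxy)benzaldehyde
Conditions: MOMCl (2.5 equiv), i-Pr2NEt, CH2Cl2, 0 °C → rt
Reagents that add atoms: chloromethyl methyl ether, COCCl
Why: Standard phenol MOM protection.

**Step 12**
Reactants: 3 + 4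
Product: 2, (E)-1-{2-hydroxy-4,6-bis(methoxymethoxy)-3-[(2R)-5-(methoxymethoxy)-5-methyl-2-(prop-1-en-2-yl)hexyl]phenyl}-3-[2,4-bis(methoxymethoxy)phenyl]prop-2-en-1-one
Conditions: KOH, EtOH/H2O, rt → 40 °C
Reagents that add atoms: none (loses H2O)
Why: Claisen–Schmidt aldol condensation gives the thermodynamic E-enone. There is no new stereocentre.

**Step 13**
Reactants: 2
Product: 17, (2S)-pentakis-MOM flavanone: (2S)-5,7-bis(MOM-oxy)-2-[2,4-bis(MOM-oxy)phenyl]-8-[(2R)-5-(MOM-oxy)-5-methyl-2-(prop-1-en-2-yl)hexyl]chroman-4-one
Conditions: NaOAc, EtOH, reflux; then preparative HPLC to isolate the (2S) diastereomer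
Reagents that add atoms: none
Why: 6-endo-trig oxa-Michael cyclisation can only use the free 2'-OH, which secures the 8-substituted regiochemistry. C2 forms reversibly with only weak induction from the remote C2'' centre, giving roughly a 1:1 mixture of (2S,2''R) and (2R,2''R) diastereomers. These are separated chromatographically, and the (2R) diastereomer is discarded.

**Step 14**
Reactants: 17
Product: 1, norkurarinol
Conditions: 3 M HCl, MeOH, 40 °C
Reagents that add atoms: none
Why: Acidolysis of the five MOM acetals, including the tertiary one, unmasks all the OH groups. The C2 and C2'' stereocentres are not affected under these conditions.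

## Compound list
1 | norkurarinol, (2S)-5,7,2',4'-tetrahydroxy-8-[(2R)-5-hydroxy-5-methyl-2-(prop-1-en-2-yl)hexyl]flavan-4-one | C=C(C)[C@H](CCC(C)(C)O)Cc1c(O)cc(O)c2c1O[C@H](c1ccc(O)cc1O)CC2=O | target
2 | MOM-protected (E)-2'-hydroxychalcone | O=C(/C=C/c1ccc(OCOC)cc1OCOC)c1c(OCOC)cc(OCOC)c(C[C@@H](CCC(C)(C)OCOC)C(C)=C)c1O | intermediate
3 | 2'-hydroxy-4',6'-bis(MOM)-3'-lavandulyl(OMOM) acetophenone | CC(=O)c1c(OCOC)cc(OCOC)c(C[C@@H](CCC(C)(C)OCOC)C(C)=C)c1O | intermediate
4 | 2,4-bis(methoxymethoxy)benzaldehyde | COCOc1ccc(C=O)c(OCOC)c1 | intermediate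
5 | 3-acetyl-4,6-dimethoxy-2H-pyran-2-one | CC(=O)C1=C(OC)C=C(OC)OC1=O | intermediate
6 | siloxyalkyne | CC(C)[Si](C(C)C)(C(C)C)OC#CC[C@@H](CCC(C)(C)OCOC)C(C)=C | intermediate
7 | methyl (3R)-6-(methoxymethoxy)-6-methyl-3-(prop-1-en-2-yl)heptanoate | COC(=O)C[C@@H](CCC(C)(C)OCOC)C(C)=C | intermediate
8 | (R)-(+)-limonene 1,2-oxide (cis/trans) | CC12OC1C[C@@H](CC2)C(C)=C | starting material
9 | (3R)-6-oxo-3-(prop-1-en-2-yl)heptanal | O=CC[C@@H](CCC(C)=O)C(C)=C | intermediate
10 | (3R)-6-oxo-3-(prop-1-en-2-yl)heptanoic acid | OC(=O)C[C@@H](CCC(C)=O)C(C)=C | intermediate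
11 | (3R)-6-hydroxy-6-methyl-3-(prop-1-en-2-yl)heptanoic acid | OC(=O)C[C@@H](CCC(C)(C)O)C(C)=C | intermediate
12 | methyl (3R)-6-hydroxy-6-methyl-3-(prop-1-en-2-yl)heptanoate | COC(=O)C[C@@H](CCC(C)(C)O)C(C)=C | intermediate
13 | 4,6-dimethoxy-2H-pyran-2-one | O=C1C=C(OC)C=C(OC)O1 | starting material
14 | 2'-OTIPS-4',6'-dimethoxy-3'-lavandulyl(OMOM) acetophenone | CC(=O)c1c(OC)cc(OC)c(C[C@@H](CCC(C)(C)OCOC)C(C)=C)c1O[Si](C(C)C)(C(C)C)C(C)C | intermediate
15 | 2',4',6'-trihydroxy-3'-lavandulyl(OMOM) acetophenone | CC(=O)c1c(O)cc(O)c(C[C@@H](CCC(C)(C)OCOC)C(C)=C)c1O | intermediate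
16 | 2,4-dihydroxybenzaldehyde | O=Cc1ccc(O)cc1O | starting material
17 | (2S)-pentakis-MOM flavanone | C=C(C)[C@H](CCC(C)(C)OCOC)Cc1c(OCOC)cc(OCOC)c2c1O[C@H](c1ccc(OCOC)cc1OCOC)CC2=O | intermediate

**Total steps:** 14.
**Longest linear sequence:** 12 (steps 1–6, 8, 9, 10, 12, 13, 14).

**Three steps most likely to fail**
1. **Step 8 (pyrone + siloxyalkyne cycloaddition).** The 4,6-dialkoxy acylpyrone is only modestly electron-poor, so reactivity or regiochemistry may fail.
   - Fallback: form the aryl–CH2 bond by cross-coupling instead. Convert the MOM-protected acid derived from 11 to its N-hydroxyphthalimide ester and couple it with 3'-bromo-2'-hydroxy-4',6'-bis(MOM)acetophenone under Ni/Zn decarboxylative conditions to give 3 directly.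
2. **Step 6 (ynolate O-silylation).** C-silylation to the silylketene may compete with the desired O-silylation.
   - Fallback: drop the ynol ether. Convert 11 (after MOM protection) to the iodide by Barton decarboxylative iodination, alkylate the aryllithium from 1,3,5-tris(MOM-oxy)benzene with it (CuI), and install the acetyl by lithiation and Weinreb acetamide.
3. **Step 10 (regioselective bis-MOM protection).** Protection of the 2'-OH instead of the 6'-OH would lead to the wrong ring closure.
   - Fallback: skip steps 9–10. Desilylate 14 with TBAF to the 2'-hydroxy-4',6'-dimethoxyacetophenone and run steps 12–13 on the methyl ethers. Remove the 5- and 7-methyl ethers with LiSPr/HMPA, then the MOM groups with HCl/MeOH. Accept C2 scrambling in the thiolate step, because the C2 epimers are separated by HPLC anyway.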